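## Structural features

The target is a biflavonoid: a (2S)-7-hydroxy-5-methoxyflavanone (rings A and C with aryl ring B) is joined through C3' of ring B to C6'' of a 5'',7'',4'''-trihydroxyflavone (rings A'', C'' and B''). The C3'–C6'' bond is a biaryl bond flanked by three oxygens (on C4', C5'' and C7''); it is hindered to make but is assumed not to be a stable stereogenic axis. C2 of the flavanone is the only stereocentre and has no stereogenic neighbour, but it is benzylic, bears O1 and lies β to the C4 ketone, so base can open ring C to the chalcone and racemise it. Five phenols must be freed at the end beside one methyl ether on C5, which is peri to the C4 carbonyl and is the first ether lost to boron or aluminium halides; the benzylic C2–O1 bond and C2''=C3'' limit how hard a hydrogenolysis may be pushed. The real difficulty is ring A'': the aryl group must stand on C6'', between the oxygens on C5'' and C7'', and not on C8'', and a flavone with a free 5''-hydroxyl can exchange these positions by acid-induced ring opening and reclosure (Wessely–Moser). The key step exploits the fact that C8a'' (bearing O1'') and C4a'' (bearing C4'') are neighbours: both can be the two carbons of a C4a''–C8a'' aryne, and the oxygen on C5'', next to C4a'', polarises it so that oxygen enters at C8a'' and the acyl carbon at C4a''. The aryne progenitor comes from a phenol with a mirror plane through C6'' and C8a'', so the 6''-aryl pattern is fixed by symmetry before ring C'' exists.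

## Logic of the disconnections

23 from 22. The five O–CH2Ph bonds are cut. Benzyl ethers allow one neutral hydrogenolysis to free all phenols while leaving the C5 methyl ether, which Lewis acidic deprotection would not respect. The gain is that every earlier intermediate is a non-acidic ether. The demand is that hydrogen uptake stops before C2''=C3'', the C4 carbonyl or the benzylic C2–O1 bond react.

22 from 17 and 21. The C2–C1' bond is cut. It is the one bond at the stereocentre that divides the molecule into a small heterocyclic acceptor and the complete flavone-bearing aryl donor, so the halves are joined and C2 is set in one operation. The forward step needs catalyst control of the enone face on an electron-rich acceptor, a free boronic acid, and no reaction at the second pyranone, whose β-carbon is fully substituted.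

17 from 16. The C1'–B bond is traced back to C1'–Cl. Chlorine is the only halogen that passes untouched through the coupling at iodine (step 3), the bromine–lithium exchange (step 5) and the fluoride step (step 7) and can still be activated afterwards. The forward borylation must engage an electron-rich aryl chloride and deliver the acid itself.

21 from 19, and 19 from 18. O1–C2 and C2–C3 of the small chromone are cut, taking C2 back to a one-carbon formamide acetal, and then the benzyl ether on the C7 oxygen. This reduces the acceptor to a commercial acetophenone. The demand is alkylation of the non-chelated hydroxyl only.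

16 from 15. O1''–C2'' is cut, opening ring C'' to the ortho-hydroxyaryl ynone. This separates ring formation from carbon–carbon bond formation. The forward closure must be 6-endo and not 5-exo.

15 from 10 and 13 (key disconnection). C4''–C4a'' and O1''–C8a'' are cut together, returning the acylphenol to an aryne progenitor and a carboxylic acid. The cut is made here because the two carbons are adjacent and the C5'' oxygen dictates which receives oxygen, so no Friedel–Crafts acylation of a crowded ring is needed. The gain is that the whole C2''–C3''–C4'' chain with ring B'' arrives in one piece and ring A'' is reduced to a symmetric phenol derivative. The demand is regioselective addition to the aryne and an acyl shift faster than protonation.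

13 from 11. The C–CO2H bond is cut, leaving a commercial terminal alkyne; the forward step is a plain carboxylation.

10 from 7, and 7 from 6. The C4a''–Si and O–SO2CF3 bonds are cut, then the C–Br bond. An ortho-bromophenol is the standard progenitor of an ortho-silylaryl triflate, and the two ortho positions of 6 are equivalent, so bromination has no regiochemical choice. The demand is that exchange at bromine spares C–Cl and the benzylic C–H bonds.

6 from 3 and 4. The biaryl bond C6''–C3' and the O–Si bond are cut. The ring B donor is a commercial boronic acid and the coupling is convergent. The demand is coupling at a di-ortho-substituted iodide without touching C–Cl.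

3 from 2, and 2 from 1. The C–I bond and then the O–Si bond are cut. The bulky silyl ether marks the oxygen that becomes O1'' and screens its two ortho carbons, so iodine should enter at the future C6''. The demand is steric control of a substitution in which the three free positions are electronically alike.

## Other disconnections considered

Alternative 1: The cut is O1–C8a of the flavanone, made after the C4 ketone is taken back to an alcohol. In the forward direction the (1S,3S)-diol carrying a triflate on the future C8a, A2, would be cyclised by intramolecular aryl ether formation (Pd(OAc)2 with a bulky di-tert-butylbiarylphosphine and Cs2CO3, or CuI with 1,10-phenanthroline). This would give the penta-O-benzyl (2S,4S)-flavan-4-ol A1, which would then be oxidised at C4 to 22.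
- In favour: the bond formed does not touch C2, so a carbinol configuration installed by reliable aldol or reduction chemistry is carried over with retention. Ring C stays at the alcohol stage until the final oxidation, so ring-opening racemisation cannot occur on the way. No boron reagent and no face-selective addition to an electron-rich chromone are needed. On security of the C2 configuration this plan is the better one.
- Against: palladium alkoxides of secondary benzylic alcohols are prone to β-hydride elimination. The triflate sits on an electron-rich ring beside a branched chain. A2 needs two controlled stereocentres although the one at C4 is erased later.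
- Comparison: structurally it deals only with ring C and leaves the ring A'' regiochemistry unsolved, so it rivals step 12 and not the key step. Mechanistically it replaces an enantio-determining carbopalladation by a stereoretentive C–O reductive elimination. In step count it spends four to five linear steps on the most advanced intermediate where the chosen plan uses one convergent step.

Alternative 2: The cut is C6''–C7'' inside ring A'', the carbocycle being traced back to a chain folded as a pyranone. In the forward direction sodium 4-methoxybenzyl oxide would open 6-(2-benzyloxy-5-bromobenzyl)-4-(4-methoxybenzyloxy)-2H-pyran-2-one A4 at the lactone carbonyl. The benzylic carbanion next to the ketone would then close onto the new ester (Dieckmann-type) to give 2-(2-benzyloxy-5-bromophenyl)-5-(4-methoxybenzyloxy)benzene-1,3-diol A3.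
- In favour: the aryl group is placed between two oxygens by connectivity and not by selectivity. The oxygen para to it emerges already distinguished. The materials are cheap and no transition metal is used. On regiochemical certainty and cost it is better than the sterically steered iodination of step 2.
- Against: the ring transformation is the uncertain event, since reclosure to the pyranone and deprotonation at the more acidic C5 methylene are unproductive equilibria that the benzylic closure has to drain. Reaching phenol 6 this way takes about six steps against three. The bromide of A3 would not survive the butyllithium step leading to 10, so a chloride would be needed.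
- Comparison: it builds only the carbocycle and forms no bond of ring C'', so it is a supply route to the aryne progenitor and not a rival to the key step. It is the equal of the chosen plan in leaving the heterocycle to the same aryne insertion. Its chloro version is kept as the fallback for step 2.

Alternative 3: The cuts are C2''–C3'' and C3''–C4''; C3'' is removed as a one-carbon unit, contracting ring C'' to a furan. In the forward direction dichlorocarbene (CHCl3, NaOH, benzyltriethylammonium chloride, or thermolysis of Cl3CCO2Na) would add across C2=C3 of the 3-silyloxy-2-arylbenzofuran A6. The dichlorocyclopropane would open with loss of chloride and silyl to the 3-chloroflavone A5 (Ciamician–Dennstedt-type ring expansion).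
- In favour: ring size is fixed by the insertion, so the 6-endo versus 5-exo question of step 8 does not arise, which is better on that point. No aryne progenitor, organolithium or triflate is needed, so a bromide on ring B is tolerated. The ring A'' regiochemistry rests, as in the chosen plan, on the symmetry of a phenol such as 6, which is equal on that point.
- Against: the enol ether double bond is tetrasubstituted and shielded by the neighbouring benzyloxy group. The silyl enol ether is labile to the hydroxide of the phase-transfer variant. The electron-rich benzyloxyarene rings compete for the carbene. A5 carries a chlorine on C3'' that must be removed later, and until then any palladium step has to tell C–Br from the vinylic C–Cl. A6 itself needs several steps from 6.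
- Comparison: carbene ring expansion is established for pyrroles, indoles and indenes but has no close counterpart on a fully substituted, oxygenated benzofuran enol ether, whereas aryne insertion into a carboxylic acid is a known reaction type. Making A6, the expansion and a dechlorination would not be shorter than steps 4, 5, 7 and 8.

Key step: step 7

Remarks on the chemistry (assumptions and design points):
- The sense of induction in step 12 is assumed to match that of the same catalyst with cyclic enones, where the (S)-ligand gives the (R)-β-aryl ketone from 3-methylcyclohexenone. Attack on the same enone face of a chromone corresponds to the (2R)-flavanone, so (R)-t-BuPyOx is specified for the (2S) product.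
- Compounds 1, 4, 11 and 18 are taken to be commercial.
- The unprotected target is assumed to have no configurationally stable C3'–C6'' axis.
- The silyl triflate 10 and the ynone 15 map correctly onto C4a''–C8a'' and C5''–C8'' of the target and need no correction.
- The plan reaches 10 in five steps by cross-coupling, keeps chloride (not bromide) on ring B because of step 5, and makes the free boronic acid (not a pinacol ester) because step 12 needs it.

## Route

Step 1
Reactants: 1 3,5-bis(benzyloxy)phenol
Product: 2 [3,5-bis(benzyloxy)phenoxy]tri(propan-2-yl)silane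
Conditions: TIPSCl, imidazole, DMF, rt
Reagents that add atoms: chlorotri(propan-2-yl)silane, CC(C)[Si](Cl)(C(C)C)C(C)C
Why: Imidazole-promoted silylation of the only free phenol; the triisopropylsilyl group is chosen for its bulk, which is to screen both neighbouring ring positions in step 2.

Step 2
Reactants: 2 [3,5-bis(benzyloxy)phenoxy]tri(propan-2-yl)silane
Product: 3 [3,5-bis(benzyloxy)-4-iodophenoxy]tri(propan-2-yl)silane
Conditions: NIS (1.0 equiv), MeCN, 0 °C to rt, dark
Reagents that add atoms: N-iodosuccinimide, O=C1CCC(=O)N1I
Why: Electrophilic aromatic iodination of a 1,3,5-trioxygenated ring; the bulky silyl ether blocks its two ortho positions, so iodine should enter between the two benzyloxy groups, at the carbon that becomes C6''.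

Step 3
Reactants: 3 [3,5-bis(benzyloxy)-4-iodophenoxy]tri(propan-2-yl)silane; 4 [2-(benzyloxy)-5-chlorophenyl]boronic acid
Product: 6 2,2',6-tris(benzyloxy)-5'-chlorobiphenyl-4-ol, via silyl-protected biaryl 5 (not isolated)
Conditions: Pd(PPh3)4 (5 mol %), K3PO4, DME/H2O, 85 °C; then TBAF, THF, rt; aq NH4Cl
Reagents that add atoms: none
Why: Suzuki–Miyaura coupling followed by fluoride cleavage of the aryl silyl ether in the same flask. Zerovalent palladium with triphenylphosphine inserts into C–I and leaves the electron-rich C–Cl alone, and the two flanking alkoxy groups are small enough for the tri-ortho-substituted biaryl to form.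

Step 4
Reactants: 6 2,2',6-tris(benzyloxy)-5'-chlorobiphenyl-4-ol
Product: 7 3-bromo-2,2',6-tris(benzyloxy)-5'-chlorobiphenyl-4-ol
Conditions: NBS (1.0 equiv), CH2Cl2, −78 to 0 °C
Reagents that add atoms: N-bromosuccinimide, O=C1CCC(=O)N1Br
Why: ortho-Bromination of a phenol by electrophilic substitution; the two free positions of the phenol ring are equivalent by symmetry, and this ring is far more electron-rich than ring B or the benzyl groups.

Step 5
Reactants: 7 3-bromo-2,2',6-tris(benzyloxy)-5'-chlorobiphenyl-4-ol
Product: 10 3,5-bis(benzyloxy)-4-[2-(benzyloxy)-5-chlorophenyl]-2-(trimethylsilyl)phenyl trifluoromethanesulfonate, via aryl trimethylsilyl ether 8 (not isolated), via lithium 2-silylphenoxide 9 (not isolated)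
Conditions: HMDS, THF, 65 °C, then evaporation; n-BuLi, THF, −78 °C; Tf2O, −78 to 0 °C
Reagents that add atoms: hexamethyldisilazane, C[Si](C)(C)N[Si](C)(C)C; trifluoromethanesulfonic anhydride, O=S(=O)(OS(=O)(=O)C(F)(F)F)C(F)(F)F
Why: O-Silylation, bromine–lithium exchange with retro-Brook (1,3 O→C silyl) rearrangement and O-triflation of the resulting phenoxide, the standard route to ortho-silylaryl triflates. At −78 °C the exchange is much faster than attack on C–Cl or benzylic deprotonation.

Step 6
Reactants: 11 1-(benzyloxy)-4-ethynylbenzene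
Product: 13 3-[4-(benzyloxy)phenyl]prop-2-ynoic acid, via lithium acetylide 12 (not isolated)
Conditions: n-BuLi, THF, −78 °C; CO2; aq HCl
Reagents that add atoms: carbon dioxide, O=C=O
Why: Deprotonation of the terminal alkyne and carboxylation of the lithium acetylide.

Step 7
Reactants: 10 3,5-bis(benzyloxy)-4-[2-(benzyloxy)-5-chlorophenyl]-2-(trimethylsilyl)phenyl trifluoromethanesulfonate; 13 3-[4-(benzyloxy)phenyl]prop-2-ynoic acid
Product: 15 1-{2,4-bis(benzyloxy)-3-[2-(benzyloxy)-5-chlorophenyl]-6-hydroxyphenyl}-3-[4-(benzyloxy)phenyl]prop-2-yn-1-one, via 3-alkoxyaryne 14 (not isolated)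
Conditions: 13 (1.2 equiv), CsF (4 equiv), THF, 110 °C, sealed tube; AcOH quench
Reagents that add atoms: none
Why: Fluoride attacks silicon of 10 and triflate departs in a 1,2-elimination to give aryne 14, while CsF also turns 13 into its cesium carboxylate. The carboxylate oxygen adds to the aryne carbon remote from the C5'' benzyloxy group (the future C8a''), the usual outcome for a 3-alkoxyaryne, leaving the negative charge on C4a'', where the adjacent C–O bond stabilises it inductively. This aryl anion attacks the neighbouring ester carbonyl through a four-membered transition state (an anionic Fries-type 1,3 O→C acyl shift) that collapses to the ketone and the phenoxide, so O1''–C8a'' forms first and C4''–C4a'' second. The closest known reaction type is the fluoride-induced insertion of arynes into the C–O bond of carboxylic acids to give ortho-hydroxyaryl ketones, applied here to an arylpropiolic acid. No ring is closed and no stereocentre is created in this step. The regioselectivity it needs is secured by the C5'' oxygen flanking the aryne, reinforced by the C6'' aryl group, which turns the benzyl group towards C4a'' and hinders attack there; the C7'' oxygen is too remote to oppose it. The acyl shift must outrun protonation of the aryl anion, which the aprotic solvent, the excess of CsF and the elevated temperature are chosen to favour. Should part of 15 react on as its phenoxide under these aprotic conditions, it would do so in the 6-endo Michael sense and give 16, the product of step 8, so nothing is lost.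

Step 8
Reactants: 15 1-{2,4-bis(benzyloxy)-3-[2-(benzyloxy)-5-chlorophenyl]-6-hydroxyphenyl}-3-[4-(benzyloxy)phenyl]prop-2-yn-1-one
Product: 16 5,7-bis(benzyloxy)-6-[2-(benzyloxy)-5-chlorophenyl]-2-[4-(benzyloxy)phenyl]-4H-chromen-4-one
Conditions: DMAP (20 mol %), DMF, 40 °C
Reagents that add atoms: none
Why: Amine-catalysed 6-endo-dig oxa-Michael cyclisation of an ortho-alkynoylphenol. The nucleophilic amine adds to the β-carbon and is displaced by the phenol oxygen, so the six-membered pyranone forms and not the five-membered aurone.

Step 9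
Reactants: 16 5,7-bis(benzyloxy)-6-[2-(benzyloxy)-5-chlorophenyl]-2-[4-(benzyloxy)phenyl]-4H-chromen-4-one
Product: 17 [4-(benzyloxy)-3-{5,7-bis(benzyloxy)-2-[4-(benzyloxy)phenyl]-4-oxo-4H-chromen-6-yl}phenyl]boronic acid
Conditions: B2(OH)4 (3 equiv), XPhos–Pd(2'-aminobiphenyl-2-yl)Cl (second-generation XPhos palladacycle, 2 mol %), XPhos (4 mol %), KOAc, EtOH/THF, 80 °C
Reagents that add atoms: tetrahydroxydiboron, OB(O)B(O)O
Why: Miyaura-type borylation of an aryl chloride with tetrahydroxydiboron, which gives the free boronic acid that step 12 requires. The bulky electron-rich phosphine allows oxidative addition to the electron-rich C–Cl bond, and benzyl ethers and the flavone are not expected to react.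

Step 10
Reactants: 18 1-(2,4-dihydroxy-6-methoxyphenyl)ethan-1-one
Product: 19 1-[4-(benzyloxy)-2-hydroxy-6-methoxyphenyl]ethan-1-one
Conditions: BnBr (1.05 equiv), K2CO3, acetone, reflux
Reagents that add atoms: benzyl bromide, BrCc1ccccc1
Why: Williamson etherification; the 2'-hydroxyl is held in a hydrogen bond to the ketone, so the more acidic and more nucleophilic 4'-hydroxyl is alkylated.

Step 11
Reactants: 19 1-[4-(benzyloxy)-2-hydroxy-6-methoxyphenyl]ethan-1-one
Product: 21 7-(benzyloxy)-5-methoxy-4H-chromen-4-one, via enaminone 20 (not isolated)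
Conditions: DMF-DMA, toluene, 95 °C; then HCl, CH2Cl2, 40 °C
Reagents that add atoms: N,N-dimethylformamide dimethyl acetal, COC(OC)N(C)C
Why: Enaminone formation at the acetyl methyl group and acid-mediated cyclisation with loss of dimethylamine, the standard chromone synthesis; the acetal supplies C2.

Step 12
Reactants: 17 [4-(benzyloxy)-3-{5,7-bis(benzyloxy)-2-[4-(benzyloxy)phenyl]-4-oxo-4H-chromen-6-yl}phenyl]boronic acid; 21 7-(benzyloxy)-5-methoxy-4H-chromen-4-one
Product: 22 (2S)-7-(benzyloxy)-2-[4-(benzyloxy)-3-{5,7-bis(benzyloxy)-2-[4-(benzyloxy)phenyl]-4-oxo-4H-chromen-6-yl}phenyl]-5-methoxy-2,3-dihydro-4H-chromen-4-one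
Conditions: 21 (1.5 equiv), Pd(OCOCF3)2 (10 mol %), (R)-t-BuPyOx [(R)-4-tert-butyl-2-(pyridin-2-yl)-4,5-dihydrooxazole] (12 mol %), NH4PF6 (30 mol %), H2O (5 equiv), ClCH2CH2Cl, 60 °C
Reagents that add atoms: none
Why: Asymmetric conjugate addition of an arylboronic acid to a chromone catalysed by cationic divalent palladium with a pyridine-oxazoline ligand (transmetalation, enantio-determining carbopalladation of C2=C3, protonolysis of the palladium enolate by water). The tert-butyl group of the (R)-ligand shields one enone face so that the aryl group is delivered to the face giving 2S. The flavone inside 17 is inert because its β-carbon is fully substituted.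

Step 13
Reactants: 22 (2S)-7-(benzyloxy)-2-[4-(benzyloxy)-3-{5,7-bis(benzyloxy)-2-[4-(benzyloxy)phenyl]-4-oxo-4H-chromen-6-yl}phenyl]-5-methoxy-2,3-dihydro-4H-chromen-4-one
Product: 23 (2S)-7-hydroxy-2-{4-hydroxy-3-[5,7-dihydroxy-2-(4-hydroxyphenyl)-4-oxo-4H-chromen-6-yl]phenyl}-5-methoxy-2,3-dihydro-4H-chromen-4-one (CNP0332590.1)
Conditions: H2 (1 atm), 10% Pd/C, THF/MeOH, rt, stopped at the calculated uptake
Reagents that add atoms: none
Why: Hydrogenolysis of the five benzyl ethers under neutral conditions; the methyl ether is inert, and aryl benzyl ethers should cleave well before C2''=C3'', the carbonyls or the C2–O1 bond react. The neutral medium avoids ring-opening racemisation at C2.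

## Compound list

1 | 3,5-bis(benzyloxy)phenol | Oc1cc(OCc2ccccc2)cc(OCc2ccccc2)c1 | starting material
2 | [3,5-bis(benzyloxy)phenoxy]tri(propan-2-yl)silane | CC(C)[Si](Oc1cc(OCc2ccccc2)cc(OCc2ccccc2)c1)(C(C)C)C(C)C | intermediate
3 | [3,5-bis(benzyloxy)-4-iodophenoxy]tri(propan-2-yl)silane | CC(C)[Si](Oc1cc(OCc2ccccc2)c(I)c(OCc2ccccc2)c1)(C(C)C)C(C)C | intermediate
4 | [2-(benzyloxy)-5-chlorophenyl]boronic acid | OB(O)c1cc(Cl)ccc1OCc1ccccc1 | starting material
5 | {[2,2',6-tris(benzyloxy)-5'-chlorobiphenyl-4-yl]oxy}tri(propan-2-yl)silane | CC(C)[Si](Oc1cc(OCc2ccccc2)c(-c2cc(Cl)ccc2OCc2ccccc2)c(OCc2ccccc2)c1)(C(C)C)C(C)C | intermediate (not isolated)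
6 | 2,2',6-tris(benzyloxy)-5'-chlorobiphenyl-4-ol, i.e. 3,5-bis(benzyloxy)-4-[2-(benzyloxy)-5-chlorophenyl]phenol | Oc1cc(OCc2ccccc2)c(-c2cc(Cl)ccc2OCc2ccccc2)c(OCc2ccccc2)c1 | intermediate
7 | 3-bromo-2,2',6-tris(benzyloxy)-5'-chlorobiphenyl-4-ol, i.e. 2-bromo-3,5-bis(benzyloxy)-4-[2-(benzyloxy)-5-chlorophenyl]phenol | Oc1cc(OCc2ccccc2)c(-c2cc(Cl)ccc2OCc2ccccc2)c(OCc2ccccc2)c1Br | intermediate
8 | {2-bromo-3,5-bis(benzyloxy)-4-[2-(benzyloxy)-5-chlorophenyl]phenoxy}trimethylsilane | C[Si](C)(C)Oc1cc(OCc2ccccc2)c(-c2cc(Cl)ccc2OCc2ccccc2)c(OCc2ccccc2)c1Br | intermediate (not isolated)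
9 | lithium 3,5-bis(benzyloxy)-4-[2-(benzyloxy)-5-chlorophenyl]-2-(trimethylsilyl)phenoxide | [Li+].[O-]c1cc(OCc2ccccc2)c(-c2cc(Cl)ccc2OCc2ccccc2)c(OCc2ccccc2)c1[Si](C)(C)C | intermediate (not isolated)
10 | 3,5-bis(benzyloxy)-4-[2-(benzyloxy)-5-chlorophenyl]-2-(trimethylsilyl)phenyl trifluoromethanesulfonate | C[Si](C)(C)c1c(OS(=O)(=O)C(F)(F)F)cc(OCc2ccccc2)c(-c2cc(Cl)ccc2OCc2ccccc2)c1OCc1ccccc1 | intermediate
11 | 1-(benzyloxy)-4-ethynylbenzene | C#Cc1ccc(OCc2ccccc2)cc1 | starting material
12 | lithium [4-(benzyloxy)phenyl]acetylide | [Li]C#Cc1ccc(OCc2ccccc2)cc1 | intermediate (not isolated)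
13 | 3-[4-(benzyloxy)phenyl]prop-2-ynoic acid | OC(=O)C#Cc1ccc(OCc2ccccc2)cc1 | intermediate
14 | 3,5-bis(benzyloxy)-4-[2-(benzyloxy)-5-chlorophenyl]benzyne (1,2-didehydrobenzene) | C1#CC(OCc2ccccc2)=C(c2cc(Cl)ccc2OCc2ccccc2)C(OCc2ccccc2)=C1 | intermediate (not isolated)
15 | 1-{2,4-bis(benzyloxy)-3-[2-(benzyloxy)-5-chlorophenyl]-6-hydroxyphenyl}-3-[4-(benzyloxy)phenyl]prop-2-yn-1-one | O=C(C#Cc1ccc(OCc2ccccc2)cc1)c1c(O)cc(OCc2ccccc2)c(-c2cc(Cl)ccc2OCc2ccccc2)c1OCc1ccccc1 | intermediate
16 | 5,7-bis(benzyloxy)-6-[2-(benzyloxy)-5-chlorophenyl]-2-[4-(benzyloxy)phenyl]-4H-chromen-4-one | O=c1cc(-c2ccc(OCc3ccccc3)cc2)oc2cc(OCc3ccccc3)c(-c3cc(Cl)ccc3OCc3ccccc3)c(OCc3ccccc3)c12 | intermediate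
17 | [4-(benzyloxy)-3-{5,7-bis(benzyloxy)-2-[4-(benzyloxy)phenyl]-4-oxo-4H-chromen-6-yl}phenyl]boronic acid | O=c1cc(-c2ccc(OCc3ccccc3)cc2)oc2cc(OCc3ccccc3)c(-c3cc(B(O)O)ccc3OCc3ccccc3)c(OCc3ccccc3)c12 | intermediate
18 | 1-(2,4-dihydroxy-6-methoxyphenyl)ethan-1-one | CC(=O)c1c(O)cc(O)cc1OC | starting material
19 | 1-[4-(benzyloxy)-2-hydroxy-6-methoxyphenyl]ethan-1-one | CC(=O)c1c(O)cc(OCc2ccccc2)cc1OC | intermediate
20 | (E)-1-[4-(benzyloxy)-2-hydroxy-6-methoxyphenyl]-3-(dimethylamino)prop-2-en-1-one | CN(C)/C=C/C(=O)c1c(O)cc(OCc2ccccc2)cc1OC | intermediate (not isolated)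
21 | 7-(benzyloxy)-5-methoxy-4H-chromen-4-one | COc1cc(OCc2ccccc2)cc2occc(=O)c12 | intermediate
22 | (2S)-7-(benzyloxy)-2-[4-(benzyloxy)-3-{5,7-bis(benzyloxy)-2-[4-(benzyloxy)phenyl]-4-oxo-4H-chromen-6-yl}phenyl]-5-methoxy-2,3-dihydro-4H-chromen-4-one | COc1cc(OCc6ccccc6)cc2c1C(=O)C[C@@H](c1ccc(OCc6ccccc6)c(-c3c(OCc6ccccc6)cc4oc(-c5ccc(OCc6ccccc6)cc5)cc(=O)c4c3OCc6ccccc6)c1)O2 | intermediate
23 | (2S)-7-hydroxy-2-{4-hydroxy-3-[5,7-dihydroxy-2-(4-hydroxyphenyl)-4-oxo-4H-chromen-6-yl]phenyl}-5-methoxy-2,3-dihydro-4H-chromen-4-one | COc1cc(O)cc2c1C(=O)C[C@@H](c1ccc(O)c(-c3c(O)cc4oc(-c5ccc(O)cc5)cc(=O)c4c3O)c1)O2 | target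

## Step count and least certain steps

Total: 13 steps. Longest linear sequence: 10 steps (steps 1, 2, 3, 4, 5, 7, 8, 9, 12, 13); steps 6, 10 and 11 are short side branches.

Step 7 (key step). The most likely failure is capture of the aryl anion by a proton before the acyl shift, so that the acid is merely O-arylated and no C4''–C4a'' bond forms. The anion sits between two oxygen substituents and the four-membered transition state needs heat, and the same heat invites loss of CO2 from the propiolate before it meets the aryne. The fallback sets out from 6 and comes back at 16. Compound 6 would be iodinated ortho to the hydroxyl (NIS, CH2Cl2, −40 °C) to give 3,5-bis(benzyloxy)-4-[2-(benzyloxy)-5-chlorophenyl]-2-iodophenol F1. F1, alkyne 11 and CO (PdCl2(PPh3)2, Et2NH, CO 1–5 bar, 80–100 °C) would then undergo a carbonylative Sonogashira coupling. There the acyl carbon comes from CO and is attached to C4a'' by palladium instead of by an aryl anion, C–I reacts in preference to C–Cl, and the diethylamine closes the ynone 15 formed in the flask to 16 in the 6-endo sense.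

Step 12. The most likely failure is slow carbopalladation of the electron-rich 5,7-dioxygenated chromone, so that protodeboronation and oxidative homocoupling consume the valuable boronic acid first. A second risk is erosion of enantiomeric purity by reversible ring opening, and the sense of induction rests on an analogy. The fallback sets out from 16 and comes back at 22.
- Suzuki–Miyaura vinylation of the chloride (potassium vinyltrifluoroborate, Pd(OAc)2, XPhos, K2CO3, THF/H2O) would give 5,7-bis(benzyloxy)-6-[2-(benzyloxy)-5-vinylphenyl]-2-[4-(benzyloxy)phenyl]-4H-chromen-4-one F2.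
- Lemieux–Johnson cleavage (OsO4 cat., NaIO4, 2,6-lutidine, dioxane/H2O) would give 4-(benzyloxy)-3-{5,7-bis(benzyloxy)-2-[4-(benzyloxy)phenyl]-4-oxo-4H-chromen-6-yl}benzaldehyde F3.
- Claisen–Schmidt condensation with 19 (KOH, EtOH/THF, rt) would give the 2'-hydroxychalcone (E)-1-[4-(benzyloxy)-2-hydroxy-6-methoxyphenyl]-3-[4-(benzyloxy)-3-{5,7-bis(benzyloxy)-2-[4-(benzyloxy)phenyl]-4-oxo-4H-chromen-6-yl}phenyl]prop-2-en-1-one F4.
- Oxa-Michael closure (NaOAc, EtOH, reflux) would give the racemic flavanone rac-7-(benzyloxy)-2-[4-(benzyloxy)-3-{5,7-bis(benzyloxy)-2-[4-(benzyloxy)phenyl]-4-oxo-4H-chromen-6-yl}phenyl]-5-methoxy-2,3-dihydro-4H-chromen-4-one F5.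
- Preparative chromatography of F5 on a chiral stationary phase would give 22, and the unwanted half could be re-equilibrated through F4 with base.

Step 2. The most likely failure is poor regioselectivity: iodination next to the silyl ether instead of between the benzyloxy groups, since the three free positions are electronically alike and only steric shielding discriminates; double iodination is a lesser risk. The fallback builds the ring with the aryl group already in place. It does not branch from an earlier compound of the route but replaces steps 1 to 3, setting out from commercial 2-(5-chloro-2-hydroxyphenyl)acetic acid F6 and coming back at 6.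
- F6 would be bis-benzylated (BnBr, K2CO3, DMF) to benzyl 2-[2-(benzyloxy)-5-chlorophenyl]acetate F7.
- F7 would acylate the dianion of methyl acetoacetate (NaH, then n-BuLi, THF, 0 °C) to give methyl 6-[2-(benzyloxy)-5-chlorophenyl]-3,5-dioxohexanoate F8.
- F8 would lactonise (DBU, toluene, reflux) to 6-[2-(benzyloxy)-5-chlorobenzyl]-4-hydroxy-2H-pyran-2-one F9.
- Mitsunobu O-alkylation (4-methoxybenzyl alcohol, PPh3, DIAD) would give 6-[2-(benzyloxy)-5-chlorobenzyl]-4-[(4-methoxybenzyl)oxy]-2H-pyran-2-one F10.
- Sodium 4-methoxybenzyl oxide in THF would open the lactone, and the benzylic carbanion would close onto the ester (Dieckmann-type; defensible by analogy with Claisen-type closures of 3,5-dioxo esters to phloroglucinols) to give 2-[2-(benzyloxy)-5-chlorophenyl]-5-[(4-methoxybenzyl)oxy]benzene-1,3-diol F11.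
- Benzylation (BnBr, K2CO3, DMF) would give 2,2',6-tris(benzyloxy)-5'-chloro-4-[(4-methoxybenzyl)oxy]biphenyl F12.
- TFA with anisole in CH2Cl2 at 0 °C would remove the 4-methoxybenzyl group to give 6.

Step 9. The most likely failure is reduction in place of borylation: hydrodechlorination, or conjugate reduction of the flavone by the diboron/ethanol system. Losses on isolating a polar, anhydride-forming boronic acid are a second risk; oxidative addition to the electron-rich chloride is slow and gives these pathways time. The fallback sets out from 16 and comes back at 17. Anhydrous Miyaura borylation (B2pin2, Pd2(dba)3, XPhos, KOAc, dioxane, 100 °C) would give the chromatographable pinacol ester 5,7-bis(benzyloxy)-6-[2-(benzyloxy)-5-(4,4,5,5-tetramethyl-1,3,2-dioxaborolan-2-yl)phenyl]-2-[4-(benzyloxy)phenyl]-4H-chromen-4-one F13. Oxidative cleavage of the pinacol unit (NaIO4, NH4OAc, acetone/H2O, rt) would then give 17.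

## Further compounds

F1 | step 7 | 3,5-bis(benzyloxy)-4-[2-(benzyloxy)-5-chlorophenyl]-2-iodophenol | Oc1cc(OCc2ccccc2)c(-c2cc(Cl)ccc2OCc2ccccc2)c(OCc2ccccc2)c1I
F2 | step 12 | 5,7-bis(benzyloxy)-6-[2-(benzyloxy)-5-vinylphenyl]-2-[4-(benzyloxy)phenyl]-4H-chromen-4-one | O=c1cc(-c2ccc(OCc3ccccc3)cc2)oc2cc(OCc3ccccc3)c(-c3cc(C=C)ccc3OCc3ccccc3)c(OCc3ccccc3)c12
F3 | step 12 | 4-(benzyloxy)-3-{5,7-bis(benzyloxy)-2-[4-(benzyloxy)phenyl]-4-oxo-4H-chromen-6-yl}benzaldehyde | O=c1cc(-c2ccc(OCc3ccccc3)cc2)oc2cc(OCc3ccccc3)c(-c3cc(C=O)ccc3OCc3ccccc3)c(OCc3ccccc3)c12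
F4 | step 12 | (E)-1-[4-(benzyloxy)-2-hydroxy-6-methoxyphenyl]-3-[4-(benzyloxy)-3-{5,7-bis(benzyloxy)-2-[4-(benzyloxy)phenyl]-4-oxo-4H-chromen-6-yl}phenyl]prop-2-en-1-one | COc1cc(OCc2ccccc2)cc(O)c1C(=O)/C=C/c1ccc(OCc2ccccc2)c(-c2c(OCc3ccccc3)cc3oc(-c4ccc(OCc5ccccc5)cc4)cc(=O)c3c2OCc2ccccc2)c1
F5 | step 12 | rac-7-(benzyloxy)-2-[4-(benzyloxy)-3-{5,7-bis(benzyloxy)-2-[4-(benzyloxy)phenyl]-4-oxo-4H-chromen-6-yl}phenyl]-5-methoxy-2,3-dihydro-4H-chromen-4-one | COc1cc(OCc6ccccc6)cc2c1C(=O)CC(c1ccc(OCc6ccccc6)c(-c3c(OCc6ccccc6)cc4oc(-c5ccc(OCc6ccccc6)cc5)cc(=O)c4c3OCc6ccccc6)c1)O2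
F6 | step 2 | 2-(5-chloro-2-hydroxyphenyl)acetic acid | OC(=O)Cc1cc(Cl)ccc1O
F7 | step 2 | benzyl 2-[2-(benzyloxy)-5-chlorophenyl]acetate | O=C(Cc1cc(Cl)ccc1OCc1ccccc1)OCc1ccccc1
F8 | step 2 | methyl 6-[2-(benzyloxy)-5-chlorophenyl]-3,5-dioxohexanoate | COC(=O)CC(=O)CC(=O)Cc1cc(Cl)ccc1OCc1ccccc1
F9 | step 2 | 6-[2-(benzyloxy)-5-chlorobenzyl]-4-hydroxy-2H-pyran-2-one | O=c1cc(O)cc(Cc2cc(Cl)ccc2OCc2ccccc2)o1
F10 | step 2 | 6-[2-(benzyloxy)-5-chlorobenzyl]-4-[(4-methoxybenzyl)oxy]-2H-pyran-2-one | O=c1cc(OCc2ccc(OC)cc2)cc(Cc2cc(Cl)ccc2OCc2ccccc2)o1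
F11 | step 2 | 2-[2-(benzyloxy)-5-chlorophenyl]-5-[(4-methoxybenzyl)oxy]benzene-1,3-diol | Oc1cc(OCc2ccc(OC)cc2)cc(O)c1-c1cc(Cl)ccc1OCc1ccccc1
F12 | step 2 | 2,2',6-tris(benzyloxy)-5'-chloro-4-[(4-methoxybenzyl)oxy]biphenyl | COc1ccc(COc2cc(OCc3ccccc3)c(-c3cc(Cl)ccc3OCc3ccccc3)c(OCc3ccccc3)c2)cc1
F13 | step 9 | 5,7-bis(benzyloxy)-6-[2-(benzyloxy)-5-(4,4,5,5-tetramethyl-1,3,2-dioxaborolan-2-yl)phenyl]-2-[4-(benzyloxy)phenyl]-4H-chromen-4-one | O=c1cc(-c2ccc(OCc3ccccc3)cc2)oc2cc(OCc3ccccc3)c(-c3cc(B4OC(C)(C)C(C)(C)O4)ccc3OCc3ccccc3)c(OCc3ccccc3)c12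
A1 | alternative 1 | penta-O-benzyl (2S,4S)-flavan-4-ol | COc1cc(OCc6ccccc6)cc2c1[C@@H](O)C[C@@H](c1ccc(OCc6ccccc6)c(-c3c(OCc6ccccc6)cc4oc(-c5ccc(OCc6ccccc6)cc5)cc(=O)c4c3OCc6ccccc6)c1)O2
A2 | alternative 1 | (1S,3S)-1-[4-(benzyloxy)-2-methoxy-6-(trifluoromethanesulfonyloxy)phenyl]-3-[4-(benzyloxy)-3-{5,7-bis(benzyloxy)-2-[4-(benzyloxy)phenyl]-4-oxo-4H-chromen-6-yl}phenyl]propane-1,3-diol | COc1cc(OCc6ccccc6)cc(OS(=O)(=O)C(F)(F)F)c1[C@@H](O)C[C@H](O)c1ccc(OCc6ccccc6)c(-c3c(OCc6ccccc6)cc4oc(-c5ccc(OCc6ccccc6)cc5)cc(=O)c4c3OCc6ccccc6)c1
A3 | alternative 2 | 2-(2-benzyloxy-5-bromophenyl)-5-(4-methoxybenzyloxy)benzene-1,3-diol | Oc1cc(OCc2ccc(OC)cc2)cc(O)c1-c1cc(Br)ccc1OCc1ccccc1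
A4 | alternative 2 | 6-(2-benzyloxy-5-bromobenzyl)-4-(4-methoxybenzyloxy)-2H-pyran-2-one | O=c1cc(OCc2ccc(OC)cc2)cc(Cc2cc(Br)ccc2OCc2ccccc2)o1
A5 | alternative 3 | 5,7-dibenzyloxy-6-(2-benzyloxy-5-bromophenyl)-2-(4-benzyloxyphenyl)-3-chlorochromen-4-one | O=c1c(Cl)c(-c2ccc(OCc3ccccc3)cc2)oc2cc(OCc3ccccc3)c(-c3cc(Br)ccc3OCc3ccccc3)c(OCc3ccccc3)c12
A6 | alternative 3 | {[4,6-bis(benzyloxy)-5-(2-benzyloxy-5-bromophenyl)-2-(4-benzyloxyphenyl)-1-benzofuran-3-yl]oxy}(tert-butyl)dimethylsilane | CC(C)(C)[Si](C)(C)Oc1c(-c2ccc(OCc3ccccc3)cc2)oc2cc(OCc3ccccc3)c(-c3cc(Br)ccc3OCc3ccccc3)c(OCc3ccccc3)c12
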